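**Plan**

1. Retrosynthesis: cut the ten O–Si bonds, then the aryl–vinyl bond of the stilbene. Then, in each of the three trans-2,3-diaryl-2,3-dihydrobenzofurans in turn (ring C with the styryl group, ring B in the middle, ring A with the 3,5-dihydroxyphenyl group), cut the C2–C3 bond by putting a nitrogen back between C2 and C3. The resulting six-membered 1,3-benzoxazine opens to an aryl aldehyde and an ortho-hydroxybenzhydrylamine, which is cut at its aryl–CH(N) bond.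
2. Enabling feature: in each dihydrobenzofuran C2 and C3 are both benzylic CH carbons, C2 bound to the ring oxygen O1 and C3 to the resorcinol carbon C3a. The ring O1–C2–N–C3–C3a–C7a therefore assembles from amine and aldehyde as an N,O-acetal. Loss of N2 from its N-nitrene (isodiazene) leaves two stabilised radicals with no β-hydrogen, held together by O1–C7a–C3a, which can only pair.
3. Forward: one linchpin, 2-bromo-6-(methoxymethoxy)-4-silyloxybenzaldehyde as its (S)- or (R)-tert-butanesulfinyl imine, is used three times in the same three-step cycle: aryl Grignard addition, acid release of amine and phenol, then condensation with 4-silyloxybenzaldehyde and nitrogen deletion. This builds ring A, then ring B, then ring C.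
4. The bromine left by each cycle is the Grignard site of the next; the last bromine takes the catechol styrene in a Mizoroki–Heck reaction, and fluoride frees the ten phenols.
5. Stereochemistry: C3 of each ring comes from the sulfinamide ((S) at sulfur for rings A and C, (R) for ring B) and is carried through nitrogen loss. C2 is set trans to C3 in the ring contraction. The (E)-alkene comes from the Heck reaction.

Key step: step 16

Abbreviations: TIPS = triisopropylsilyl, TBS = tert-butyldimethylsilyl, MOM = methoxymethyl; "anomeric amide" = N-(benzyloxy)-N-(pivaloyloxy)-4-(trifluoromethyl)benzamide. Ar-A = (2R,3R)-3-[3,5-bis(TIPS-oxy)phenyl]-6-(TIPS-oxy)-2-[4-(TIPS-oxy)phenyl]-2,3-dihydro-1-benzofuran-4-yl. Ar-B = (2S,3S)-3-(Ar-A)-6-(TIPS-oxy)-2-[4-(TIPS-oxy)phenyl]-2,3-dihydro-1-benzofuran-4-yl.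

Assumption: aryl Grignard additions to the N-tert-butanesulfinyl aldimines in CH2Cl2 follow the closed, magnesium-bridged chair transition state, so that (S) at sulfur gives the (R)-carbinamine carbon here. If chelation by the ortho acetal oxygen reverses this sense, the two sulfinamide enantiomers are exchanged between steps 4 and 5.

**Route**

Step 1
Reactants: 1 2-bromo-4,6-dimethoxybenzaldehyde
Product: 2 2-bromo-4,6-dihydroxybenzaldehyde
Conditions: BBr3 (4 equiv), CH2Cl2, −78 to 23 °C; then H2O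
Reagents that add atoms: none
Why: Lewis-acid cleavage of aryl methyl ethers (BBr3 demethylation) removes both methyl groups, and the aldehyde and the aryl bromide should be inert.

Step 2
Reactants: 2 2-bromo-4,6-dihydroxybenzaldehyde
Product: 3 2-bromo-6-hydroxy-4-(TIPS-oxy)benzaldehyde
Conditions: TIPSCl (1.05 equiv), imidazole (2.2 equiv), DMF, 0 °C
Reagents that add atoms: chlorotri(propan-2-yl)silane, CC(C)[Si](Cl)(C(C)C)C(C)C
Why: Selective O-silylation should take the 4-hydroxyl, which is para to the formyl group and free, while the 6-hydroxyl is held in a hydrogen bond to the carbonyl oxygen.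

Step 3
Reactants: 3 2-bromo-6-hydroxy-4-(TIPS-oxy)benzaldehyde
Product: 4 2-bromo-6-(MOM-oxy)-4-(TIPS-oxy)benzaldehyde
Conditions: MOMCl (1.5 equiv), i-Pr2NEt (2 equiv), CH2Cl2, 0 to 23 °C
Reagents that add atoms: chloromethyl methyl ether, COCCl
Why: O-alkylation of the remaining phenol gives the acetal that later falls off in the same acid step as the sulfinyl group, while the aryl TIPS ether stays.

Step 4
Reactants: 4 2-bromo-6-(MOM-oxy)-4-(TIPS-oxy)benzaldehyde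
Product: 5 (S,E)-N-{[2-bromo-6-(MOM-oxy)-4-(TIPS-oxy)phenyl]methylidene}-2-methylpropane-2-sulfinamide
Conditions: (S)-tert-butanesulfinamide (1.1 equiv), Ti(OEt)4 (2 equiv), THF, 23 to 50 °C
Reagents that add atoms: (S)-2-methylpropane-2-sulfinamide, CC(C)(C)[S@](=O)N
Why: Titanium-alkoxide-mediated condensation of an aldehyde with tert-butanesulfinamide gives the (E)-N-sulfinyl aldimine, with Ti(OEt)4 acting as Lewis acid and water scavenger; no carbon stereocentre is formed.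

Step 5
Reactants: 4 2-bromo-6-(MOM-oxy)-4-(TIPS-oxy)benzaldehyde
Product: 6 (R,E)-N-{[2-bromo-6-(MOM-oxy)-4-(TIPS-oxy)phenyl]methylidene}-2-methylpropane-2-sulfinamide
Conditions: (R)-tert-butanesulfinamide (1.1 equiv), Ti(OEt)4 (2 equiv), THF, 23 to 50 °C
Reagents that add atoms: (R)-2-methylpropane-2-sulfinamide, CC(C)(C)[S@@](=O)N
Why: The same condensation as in step 4 gives the enantiomeric auxiliary imine needed for ring B.

Step 6
Reactants: 7 5-bromobenzene-1,3-diol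
Product: 8 1-bromo-3,5-bis(TIPS-oxy)benzene
Conditions: TIPSCl (2.3 equiv), imidazole (5 equiv), DMF, 23 °C
Reagents that add atoms: chlorotri(propan-2-yl)silane, CC(C)[Si](Cl)(C(C)C)C(C)C
Why: Standard silylation of both phenols gives ethers that tolerate organomagnesium reagents and HCl in methanol.

Step 7
Reactants: 9 4-hydroxybenzaldehyde
Product: 10 4-(TIPS-oxy)benzaldehyde
Conditions: TIPSCl (1.1 equiv), imidazole (2.5 equiv), DMF, 23 °C
Reagents that add atoms: chlorotri(propan-2-yl)silane, CC(C)[Si](Cl)(C(C)C)C(C)C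
Why: Standard phenol silylation gives the aldehyde partner that supplies C2 and its aryl group in all three cycles.

Step 8
Reactants: 8 1-bromo-3,5-bis(TIPS-oxy)benzene and 5 (S)-sulfinyl imine
Product: 12 (S)-N-{(R)-[2-bromo-6-(MOM-oxy)-4-(TIPS-oxy)phenyl][3,5-bis(TIPS-oxy)phenyl]methyl}-2-methylpropane-2-sulfinamide, via Grignard reagent 11 (not isolated)
Conditions: 8, Mg turnings, I2 (cat.), THF, 45 °C; then add to 5 in CH2Cl2, −48 to 23 °C; H2O quench
Reagents that add atoms: none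
Why: 1,2-Addition of an aryl Grignard reagent to an N-tert-butanesulfinyl aldimine through the closed six-membered transition state (magnesium on the sulfinyl oxygen, tert-butyl equatorial) should set the (R)-carbon that becomes C3 of ring A; the Grignard reagent does not exchange with the aryl bromide of the imine.

Step 9
Reactants: 12 ring A sulfinamide
Product: 13 2-{(R)-amino[3,5-bis(TIPS-oxy)phenyl]methyl}-3-bromo-5-(TIPS-oxy)phenol
Conditions: HCl (4 M in 1,4-dioxane, 6 equiv), MeOH, 23 °C; concentrate; aq. NaHCO3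
Reagents that add atoms: none
Why: Acid methanolysis cleaves the N–S bond and the MOM acetal in one operation, while aryl TIPS ethers and the aryl bromide should survive.

Step 10
Reactants: 13 ring A aminophenol and 10 4-(TIPS-oxy)benzaldehyde
Product: 16 (2R,3R)-4-bromo-3-[3,5-bis(TIPS-oxy)phenyl]-6-(TIPS-oxy)-2-[4-(TIPS-oxy)phenyl]-2,3-dihydro-1-benzofuran, via ring A benzoxazine 14 (not isolated), via ring A isodiazene 15 (not isolated)
Conditions: 10 (1.1 equiv), 4 Å molecular sieves, THF, 40 °C; then anomeric amide (1.5 equiv), THF, 45 °C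
Reagents that add atoms: none
Why: Proposed new method: the nitrogen deletion described under step 16, here on the simplest member of the series, in which the ring tautomer 14 of the imine is N-aminated by the anomeric amide, isodiazene 15 loses N2 and the tethered benzylic radical pair closes the five-membered ring with retention at C3 (R) and trans at C2; the closest known reaction type is ring contraction of cyclic secondary benzylic amines by anomeric-amide nitrogen deletion.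

Step 11
Reactants: 16 ring A bromide and 6 (R)-sulfinyl imine
Product: 19 (R)-N-{(S)-[2-bromo-6-(MOM-oxy)-4-(TIPS-oxy)phenyl](Ar-A)methyl}-2-methylpropane-2-sulfinamide, via ring A aryllithium 17 (not isolated), via ring A arylmagnesium bromide 18 (not isolated)
Conditions: n-BuLi (1.05 equiv), THF, −78 °C; MgBr2·OEt2 (1.2 equiv), −78 to −40 °C; then 6 (1.3 equiv) in CH2Cl2, −48 to 23 °C; H2O quench
Reagents that add atoms: none
Why: Bromine–lithium exchange, transmetalation to magnesium and the same sulfinyl imine addition as in step 8, now with (R) at sulfur, should set the (S)-carbon (C3 of ring B) under reagent control regardless of the ring A stereocentres.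

Step 12
Reactants: 19 ring B sulfinamide
Product: 20 2-[(S)-amino(Ar-A)methyl]-3-bromo-5-(TIPS-oxy)phenol
Conditions: HCl (4 M in 1,4-dioxane, 6 equiv), MeOH, 23 °C; concentrate; aq. NaHCO3
Reagents that add atoms: none
Why: The same acid methanolysis as in step 9 removes the sulfinyl and MOM groups; the benzylic C2–O bond of ring A, flanked by a silyloxyphenyl group, should not ionise under these conditions.

Step 13
Reactants: 20 ring B aminophenol and 10 4-(TIPS-oxy)benzaldehyde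
Product: 23 (2S,3S)-4-bromo-3-(Ar-A)-6-(TIPS-oxy)-2-[4-(TIPS-oxy)phenyl]-2,3-dihydro-1-benzofuran, via ring B benzoxazine 21 (not isolated), via ring B isodiazene 22 (not isolated)
Conditions: 10 (1.1 equiv), 4 Å molecular sieves, THF, 40 °C; then anomeric amide (1.5 equiv), THF, 45 °C
Reagents that add atoms: none
Why: Proposed new method: the same sequence as in step 10 (ring-closed N,O-acetal 21, N-amination, isodiazene 22, loss of N2, pairing of the α-aryloxybenzyl and diarylmethyl radicals) should contract the six-membered ring to ring B with retention of the (S) centre at C3 and trans closure at C2; the closest known reaction type is again anomeric-amide nitrogen deletion of cyclic secondary benzylic amines.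

Step 14
Reactants: 23 ring B bromide and 5 (S)-sulfinyl imine
Product: 26 (S)-N-{(R)-[2-bromo-6-(MOM-oxy)-4-(TIPS-oxy)phenyl](Ar-B)methyl}-2-methylpropane-2-sulfinamide, via ring B aryllithium 24 (not isolated), via ring B arylmagnesium bromide 25 (not isolated)
Conditions: n-BuLi (1.05 equiv), THF, −78 °C; MgBr2·OEt2 (1.2 equiv), −78 to −40 °C; then 5 (1.3 equiv) in CH2Cl2, −48 to 23 °C; H2O quench
Reagents that add atoms: none
Why: The same exchange, transmetalation and sulfinyl imine addition as in step 11, with (S) at sulfur, should set the (R)-carbon that becomes C3 of ring C by reagent control.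

Step 15
Reactants: 26 ring C sulfinamide
Product: 27 2-[(R)-amino(Ar-B)methyl]-3-bromo-5-(TIPS-oxy)phenol
Conditions: HCl (4 M in 1,4-dioxane, 6 equiv), MeOH, 23 °C; concentrate; aq. NaHCO3
Reagents that add atoms: none
Why: Acid methanolysis as in steps 9 and 12 frees the amine and the ortho phenol; no stilbene is present yet, so the acid meets no acid-sensitive alkene.

Step 16
Reactants: 27 ring C aminophenol and 10 4-(TIPS-oxy)benzaldehyde
Product: 30 (2R,3R)-4-bromo-3-(Ar-B)-6-(TIPS-oxy)-2-[4-(TIPS-oxy)phenyl]-2,3-dihydro-1-benzofuran, via ring C benzoxazine 28 (not isolated), via ring C isodiazene 29 (not isolated)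
Conditions: 10 (1.1 equiv), 4 Å molecular sieves, THF, 40 °C; then anomeric amide (1.5 equiv), THF, 45 °C
Reagents that add atoms: none
Why: Proposed new method: amine 27 and aldehyde 10 condense to an imine that closes by 6-endo-trig attack of the phenol oxygen on C=N (ring–chain tautomerism) to benzoxazine 28, whose N–H is aminated by the anomeric amide; loss of pivalate and of benzyl 4-(trifluoromethyl)benzoate gives isodiazene 29, which expels N2 and leaves an α-aryloxybenzyl radical at C2 and a diarylmethyl radical at C3, joined through O1–C7a–C3a, that pair to the five-membered ring, so the six-membered ring O1–C2–N–C3–C3a–C7a contracts by one atom. The closest known reaction type is nitrogen deletion of secondary benzylic amines with anomeric amides (tetrahydroisoquinolines to indanes) and the isodiazene contraction of pyrrolidines to cyclobutanes; what is new is that the nitrogen is part of an N,O-acetal. C3 should keep the (R) configuration set in step 14 because the tethered singlet radical pair should close faster than the diarylmethyl radical can turn about its C3–C3a bond, as in the stereoretentive pyrrolidine contractions, and C2 should come out trans to the C3 aryl group because the freely reversible aminal sits as the 2,4-trans isomer (peri strain from the C5 bromine puts the 4-aryl group axial) and trans closure is also the less crowded one. The step needs C–C pairing to win over other fates: neither radical has a β-hydrogen, so disproportionation is shut off; the open imine tautomer has no N–H and is drained through the ring form; tautomerisation of the isodiazene to a hydrazone remains the competitor and should be slow in aprotic THF. The aryl bromide, the silyl ethers and the two finished dihydrobenzofurans should be inert to the reagent.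

Step 17
Reactants: 31 3,4-dihydroxybenzaldehyde
Product: 32 3,4-bis(TBS-oxy)benzaldehyde
Conditions: TBSCl (2.4 equiv), imidazole (5 equiv), DMF, 23 °C
Reagents that add atoms: tert-butyl(chloro)dimethylsilane, CC(C)(C)[Si](C)(C)Cl
Why: Standard catechol bis-silylation; this ring meets no acid later, so the smaller TBS groups suffice.

Step 18
Reactants: 32 3,4-bis(TBS-oxy)benzaldehyde
Product: 33 4-ethenyl-1,2-bis(TBS-oxy)benzene
Conditions: Ph3PCH3Br (1.3 equiv), KOt-Bu (1.25 equiv), THF, 0 °C; then 32, 0 to 23 °C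
Reagents that add atoms: methyltriphenylphosphonium bromide, [Br-].C[P+](c1ccccc1)(c1ccccc1)c1ccccc1
Why: Wittig methylenation of an aryl aldehyde with the non-stabilised ylide gives the styrene and leaves aryl silyl ethers untouched.

Step 19
Reactants: 30 ring C bromide and 33 4-ethenyl-1,2-bis(TBS-oxy)benzene
Product: 34 (2R,3R)-4-{(E)-2-[3,4-bis(TBS-oxy)phenyl]ethenyl}-3-(Ar-B)-6-(TIPS-oxy)-2-[4-(TIPS-oxy)phenyl]-2,3-dihydro-1-benzofuran
Conditions: 33 (2 equiv), Pd[P(t-Bu)3]2 (10 mol%), Cy2NMe (2 equiv), 1,4-dioxane, 80 °C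
Reagents that add atoms: none
Why: Mizoroki–Heck reaction with a zerovalent palladium catalyst carrying the bulky, electron-rich tri-tert-butylphosphine, which should add into the hindered bromide; syn insertion and syn β-hydride elimination give the (E)-stilbene, and the amine base spares the silyl ethers.

Step 20
Reactants: 34 deca-silyl ether
Product: 35 target decaphenol
Conditions: n-Bu4NF (15 equiv), AcOH (15 equiv), THF, 0 to 23 °C, argon
Reagents that add atoms: none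
Why: Fluoride cleavage of all ten aryl silyl ethers, buffered with acetic acid so that the phenols stay protonated; this avoids the strong acid that would cyclise the stilbene onto ring B and the free phenoxides that would open the rings through para-quinone methides.

**Compound list**

1 | 2-bromo-4,6-dimethoxybenzaldehyde | COc1cc(OC)c(C=O)c(Br)c1 | starting material
2 | 2-bromo-4,6-dihydroxybenzaldehyde | Oc1cc(O)c(C=O)c(Br)c1 | intermediate
3 | 2-bromo-6-hydroxy-4-(TIPS-oxy)benzaldehyde | O=Cc1c(O)cc(O[Si](C(C)C)(C(C)C)C(C)C)cc1Br | intermediate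
4 | 2-bromo-6-(MOM-oxy)-4-(TIPS-oxy)benzaldehyde | O=Cc1c(OCOC)cc(O[Si](C(C)C)(C(C)C)C(C)C)cc1Br | intermediate
5 | (S,E)-N-{[2-bromo-6-(MOM-oxy)-4-(TIPS-oxy)phenyl]methylidene}-2-methylpropane-2-sulfinamide | Brc1cc(O[Si](C(C)C)(C(C)C)C(C)C)cc(OCOC)c1/C=N/[S@@](=O)C(C)(C)C | intermediate
6 | (R,E)-N-{[2-bromo-6-(MOM-oxy)-4-(TIPS-oxy)phenyl]methylidene}-2-methylpropane-2-sulfinamide | Brc1cc(O[Si](C(C)C)(C(C)C)C(C)C)cc(OCOC)c1/C=N/[S@](=O)C(C)(C)C | intermediate
7 | 5-bromobenzene-1,3-diol | Oc1cc(O)cc(Br)c1 | starting material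
8 | 1-bromo-3,5-bis(TIPS-oxy)benzene | Brc1cc(O[Si](C(C)C)(C(C)C)C(C)C)cc(O[Si](C(C)C)(C(C)C)C(C)C)c1 | intermediate
9 | 4-hydroxybenzaldehyde | O=Cc1ccc(O)cc1 | starting material
10 | 4-(TIPS-oxy)benzaldehyde | O=Cc1ccc(O[Si](C(C)C)(C(C)C)C(C)C)cc1 | intermediate
11 | [3,5-bis(TIPS-oxy)phenyl]magnesium bromide | Br[Mg]c1cc(O[Si](C(C)C)(C(C)C)C(C)C)cc(O[Si](C(C)C)(C(C)C)C(C)C)c1 | intermediate
12 | (S)-N-{(R)-[2-bromo-6-(MOM-oxy)-4-(TIPS-oxy)phenyl][3,5-bis(TIPS-oxy)phenyl]methyl}-2-methylpropane-2-sulfinamide | Brc1cc(O[Si](C(C)C)(C(C)C)C(C)C)cc(OCOC)c1[C@@H](c1cc(O[Si](C(C)C)(C(C)C)C(C)C)cc(O[Si](C(C)C)(C(C)C)C(C)C)c1)N[S@@](=O)C(C)(C)C | intermediate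
13 | 2-{(R)-amino[3,5-bis(TIPS-oxy)phenyl]methyl}-3-bromo-5-(TIPS-oxy)phenol | Brc1cc(O[Si](C(C)C)(C(C)C)C(C)C)cc(O)c1[C@@H](c1cc(O[Si](C(C)C)(C(C)C)C(C)C)cc(O[Si](C(C)C)(C(C)C)C(C)C)c1)N | intermediate
14 | (2S,4R)-5-bromo-4-[3,5-bis(TIPS-oxy)phenyl]-7-(TIPS-oxy)-2-[4-(TIPS-oxy)phenyl]-3,4-dihydro-2H-1,3-benzoxazine | Brc1cc(O[Si](C(C)C)(C(C)C)C(C)C)cc2c1[C@@H](c1cc(O[Si](C(C)C)(C(C)C)C(C)C)cc(O[Si](C(C)C)(C(C)C)C(C)C)c1)N[C@H](c1ccc(O[Si](C(C)C)(C(C)C)C(C)C)cc1)O2 | intermediate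
15 | N-nitrene (isodiazene) of benzoxazine 14 | Brc1cc(O[Si](C(C)C)(C(C)C)C(C)C)cc2c1[C@@H](c1cc(O[Si](C(C)C)(C(C)C)C(C)C)cc(O[Si](C(C)C)(C(C)C)C(C)C)c1)[N+](=[N-])[C@H](c1ccc(O[Si](C(C)C)(C(C)C)C(C)C)cc1)O2 | intermediate
16 | (2R,3R)-4-bromo-3-[3,5-bis(TIPS-oxy)phenyl]-6-(TIPS-oxy)-2-[4-(TIPS-oxy)phenyl]-2,3-dihydro-1-benzofuran (Ar-A bromide) | Brc1cc(O[Si](C(C)C)(C(C)C)C(C)C)cc2c1[C@@H](c1cc(O[Si](C(C)C)(C(C)C)C(C)C)cc(O[Si](C(C)C)(C(C)C)C(C)C)c1)[C@H](c1ccc(O[Si](C(C)C)(C(C)C)C(C)C)cc1)O2 | intermediate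
17 | Ar-A lithium (4-lithio analogue of 16) | [Li]c1cc(O[Si](C(C)C)(C(C)C)C(C)C)cc2c1[C@@H](c1cc(O[Si](C(C)C)(C(C)C)C(C)C)cc(O[Si](C(C)C)(C(C)C)C(C)C)c1)[C@H](c1ccc(O[Si](C(C)C)(C(C)C)C(C)C)cc1)O2 | intermediate
18 | Ar-A magnesium bromide | Br[Mg]c1cc(O[Si](C(C)C)(C(C)C)C(C)C)cc2c1[C@@H](c1cc(O[Si](C(C)C)(C(C)C)C(C)C)cc(O[Si](C(C)C)(C(C)C)C(C)C)c1)[C@H](c1ccc(O[Si](C(C)C)(C(C)C)C(C)C)cc1)O2 | intermediate
19 | (R)-N-{(S)-[2-bromo-6-(MOM-oxy)-4-(TIPS-oxy)phenyl](Ar-A)methyl}-2-methylpropane-2-sulfinamide | COCOc1cc(O[Si](C(C)C)(C(C)C)C(C)C)cc(Br)c1[C@@H](N[S@](=O)C(C)(C)C)c1cc(O[Si](C(C)C)(C(C)C)C(C)C)cc2c1[C@@H](c1cc(O[Si](C(C)C)(C(C)C)C(C)C)cc(O[Si](C(C)C)(C(C)C)C(C)C)c1)[C@H](c1ccc(O[Si](C(C)C)(C(C)C)C(C)C)cc1)O2 | intermediate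
20 | 2-[(S)-amino(Ar-A)methyl]-3-bromo-5-(TIPS-oxy)phenol | Oc1cc(O[Si](C(C)C)(C(C)C)C(C)C)cc(Br)c1[C@@H](N)c1cc(O[Si](C(C)C)(C(C)C)C(C)C)cc2c1[C@@H](c1cc(O[Si](C(C)C)(C(C)C)C(C)C)cc(O[Si](C(C)C)(C(C)C)C(C)C)c1)[C@H](c1ccc(O[Si](C(C)C)(C(C)C)C(C)C)cc1)O2 | intermediate
21 | (2R,4S)-5-bromo-4-(Ar-A)-7-(TIPS-oxy)-2-[4-(TIPS-oxy)phenyl]-3,4-dihydro-2H-1,3-benzoxazine | CC(C)[Si](C(C)C)(C(C)C)Oc1ccc([C@H]2Oc3cc(O[Si](C(C)C)(C(C)C)C(C)C)cc(Br)c3[C@@H](N2)c2cc(O[Si](C(C)C)(C(C)C)C(C)C)cc3c2[C@@H](c2cc(O[Si](C(C)C)(C(C)C)C(C)C)cc(O[Si](C(C)C)(C(C)C)C(C)C)c2)[C@H](c2ccc(O[Si](C(C)C)(C(C)C)C(C)C)cc2)O3)cc1 | intermediate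
22 | N-nitrene (isodiazene) of benzoxazine 21 | CC(C)[Si](C(C)C)(C(C)C)Oc1ccc([C@H]2Oc3cc(O[Si](C(C)C)(C(C)C)C(C)C)cc(Br)c3[C@@H]([N+]2=[N-])c2cc(O[Si](C(C)C)(C(C)C)C(C)C)cc3c2[C@@H](c2cc(O[Si](C(C)C)(C(C)C)C(C)C)cc(O[Si](C(C)C)(C(C)C)C(C)C)c2)[C@H](c2ccc(O[Si](C(C)C)(C(C)C)C(C)C)cc2)O3)cc1 | intermediate
23 | (2S,3S)-4-bromo-3-(Ar-A)-6-(TIPS-oxy)-2-[4-(TIPS-oxy)phenyl]-2,3-dihydro-1-benzofuran (Ar-B bromide) | CC(C)[Si](C(C)C)(C(C)C)Oc1ccc([C@H]2Oc3cc(O[Si](C(C)C)(C(C)C)C(C)C)cc(Br)c3[C@@H]2c2cc(O[Si](C(C)C)(C(C)C)C(C)C)cc3c2[C@@H](c2cc(O[Si](C(C)C)(C(C)C)C(C)C)cc(O[Si](C(C)C)(C(C)C)C(C)C)c2)[C@H](c2ccc(O[Si](C(C)C)(C(C)C)C(C)C)cc2)O3)cc1 | intermediate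
24 | Ar-B lithium (4-lithio analogue of 23) | CC(C)[Si](C(C)C)(C(C)C)Oc1ccc([C@H]2Oc3cc(O[Si](C(C)C)(C(C)C)C(C)C)cc([Li])c3[C@@H]2c2cc(O[Si](C(C)C)(C(C)C)C(C)C)cc3c2[C@@H](c2cc(O[Si](C(C)C)(C(C)C)C(C)C)cc(O[Si](C(C)C)(C(C)C)C(C)C)c2)[C@H](c2ccc(O[Si](C(C)C)(C(C)C)C(C)C)cc2)O3)cc1 | intermediate
25 | Ar-B magnesium bromide | CC(C)[Si](C(C)C)(C(C)C)Oc1ccc([C@H]2Oc3cc(O[Si](C(C)C)(C(C)C)C(C)C)cc([Mg]Br)c3[C@@H]2c2cc(O[Si](C(C)C)(C(C)C)C(C)C)cc3c2[C@@H](c2cc(O[Si](C(C)C)(C(C)C)C(C)C)cc(O[Si](C(C)C)(C(C)C)C(C)C)c2)[C@H](c2ccc(O[Si](C(C)C)(C(C)C)C(C)C)cc2)O3)cc1 | intermediate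
26 | (S)-N-{(R)-[2-bromo-6-(MOM-oxy)-4-(TIPS-oxy)phenyl](Ar-B)methyl}-2-methylpropane-2-sulfinamide | CC(C)[Si](C(C)C)(C(C)C)Oc1ccc([C@H]2Oc3cc(O[Si](C(C)C)(C(C)C)C(C)C)cc([C@@H](N[S@@](=O)C(C)(C)C)c4c(Br)cc(O[Si](C(C)C)(C(C)C)C(C)C)cc4OCOC)c3[C@@H]2c2cc(O[Si](C(C)C)(C(C)C)C(C)C)cc3c2[C@@H](c2cc(O[Si](C(C)C)(C(C)C)C(C)C)cc(O[Si](C(C)C)(C(C)C)C(C)C)c2)[C@H](c2ccc(O[Si](C(C)C)(C(C)C)C(C)C)cc2)O3)cc1 | intermediate
27 | 2-[(R)-amino(Ar-B)methyl]-3-bromo-5-(TIPS-oxy)phenol | CC(C)[Si](C(C)C)(C(C)C)Oc1ccc([C@H]2Oc3cc(O[Si](C(C)C)(C(C)C)C(C)C)cc([C@@H](N)c4c(Br)cc(O[Si](C(C)C)(C(C)C)C(C)C)cc4O)c3[C@@H]2c2cc(O[Si](C(C)C)(C(C)C)C(C)C)cc3c2[C@@H](c2cc(O[Si](C(C)C)(C(C)C)C(C)C)cc(O[Si](C(C)C)(C(C)C)C(C)C)c2)[C@H](c2ccc(O[Si](C(C)C)(C(C)C)C(C)C)cc2)O3)cc1 | intermediate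
28 | (2S,4R)-5-bromo-4-(Ar-B)-7-(TIPS-oxy)-2-[4-(TIPS-oxy)phenyl]-3,4-dihydro-2H-1,3-benzoxazine | CC(C)[Si](C(C)C)(C(C)C)Oc1ccc([C@H]2Oc3cc(O[Si](C(C)C)(C(C)C)C(C)C)cc([C@@H]4c5c(Br)cc(O[Si](C(C)C)(C(C)C)C(C)C)cc5O[C@H](N4)c4ccc(O[Si](C(C)C)(C(C)C)C(C)C)cc4)c3[C@@H]2c2cc(O[Si](C(C)C)(C(C)C)C(C)C)cc3c2[C@@H](c2cc(O[Si](C(C)C)(C(C)C)C(C)C)cc(O[Si](C(C)C)(C(C)C)C(C)C)c2)[C@H](c2ccc(O[Si](C(C)C)(C(C)C)C(C)C)cc2)O3)cc1 | intermediate
29 | N-nitrene (isodiazene) of benzoxazine 28 | CC(C)[Si](C(C)C)(C(C)C)Oc1ccc([C@H]2Oc3cc(O[Si](C(C)C)(C(C)C)C(C)C)cc([C@@H]4c5c(Br)cc(O[Si](C(C)C)(C(C)C)C(C)C)cc5O[C@H]([N+]4=[N-])c4ccc(O[Si](C(C)C)(C(C)C)C(C)C)cc4)c3[C@@H]2c2cc(O[Si](C(C)C)(C(C)C)C(C)C)cc3c2[C@@H](c2cc(O[Si](C(C)C)(C(C)C)C(C)C)cc(O[Si](C(C)C)(C(C)C)C(C)C)c2)[C@H](c2ccc(O[Si](C(C)C)(C(C)C)C(C)C)cc2)O3)cc1 | intermediate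
30 | (2R,3R)-4-bromo-3-(Ar-B)-6-(TIPS-oxy)-2-[4-(TIPS-oxy)phenyl]-2,3-dihydro-1-benzofuran | CC(C)[Si](C(C)C)(C(C)C)Oc1ccc([C@H]2Oc3cc(O[Si](C(C)C)(C(C)C)C(C)C)cc([C@@H]4c5c(Br)cc(O[Si](C(C)C)(C(C)C)C(C)C)cc5O[C@H]4c4ccc(O[Si](C(C)C)(C(C)C)C(C)C)cc4)c3[C@@H]2c2cc(O[Si](C(C)C)(C(C)C)C(C)C)cc3c2[C@@H](c2cc(O[Si](C(C)C)(C(C)C)C(C)C)cc(O[Si](C(C)C)(C(C)C)C(C)C)c2)[C@H](c2ccc(O[Si](C(C)C)(C(C)C)C(C)C)cc2)O3)cc1 | intermediate
31 | 3,4-dihydroxybenzaldehyde | O=Cc1ccc(O)c(O)c1 | starting material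
32 | 3,4-bis(TBS-oxy)benzaldehyde | O=Cc1ccc(O[Si](C)(C)C(C)(C)C)c(O[Si](C)(C)C(C)(C)C)c1 | intermediate
33 | 4-ethenyl-1,2-bis(TBS-oxy)benzene | C=Cc1ccc(O[Si](C)(C)C(C)(C)C)c(O[Si](C)(C)C(C)(C)C)c1 | intermediate
34 | (2R,3R)-4-{(E)-2-[3,4-bis(TBS-oxy)phenyl]ethenyl}-3-(Ar-B)-6-(TIPS-oxy)-2-[4-(TIPS-oxy)phenyl]-2,3-dihydro-1-benzofuran (deca-silyl ether of the target) | CC(C)[Si](C(C)C)(C(C)C)Oc1ccc([C@H]2Oc3cc(O[Si](C(C)C)(C(C)C)C(C)C)cc([C@@H]4c5c(/C=C/c6ccc(O[Si](C)(C)C(C)(C)C)c(O[Si](C)(C)C(C)(C)C)c6)cc(O[Si](C(C)C)(C(C)C)C(C)C)cc5O[C@H]4c4ccc(O[Si](C(C)C)(C(C)C)C(C)C)cc4)c3[C@@H]2c2cc(O[Si](C(C)C)(C(C)C)C(C)C)cc3c2[C@@H](c2cc(O[Si](C(C)C)(C(C)C)C(C)C)cc(O[Si](C(C)C)(C(C)C)C(C)C)c2)[C@H](c2ccc(O[Si](C(C)C)(C(C)C)C(C)C)cc2)O3)cc1 | intermediate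
35 | target: ring C (2R,3R)-4-[(E)-2-(3,4-dihydroxyphenyl)ethenyl]-6-hydroxy-2-(4-hydroxyphenyl)-2,3-dihydro-1-benzofuran, bound at C3 to C4 of ring B (2S,3S)-6-hydroxy-2-(4-hydroxyphenyl)-2,3-dihydro-1-benzofuran, bound at C3 to C4 of ring A (2R,3R)-3-(3,5-dihydroxyphenyl)-6-hydroxy-2-(4-hydroxyphenyl)-2,3-dihydro-1-benzofuran | Oc1ccc([C@H]2Oc3cc(O)cc([C@@H]4c5c(/C=C/c6ccc(O)c(O)c6)cc(O)cc5O[C@H]4c4ccc(O)cc4)c3[C@@H]2c2cc(O)cc3c2[C@@H](c2cc(O)cc(O)c2)[C@H](c2ccc(O)cc2)O3)cc1 | target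

**Summary**

Total step count: 20. Longest linear sequence: 15 steps (steps 1, 2, 3, 4, 8 to 16, 19 and 20).

The three steps most likely to fail, each with its fallback:

Step 16. What may go wrong: too little of the ring tautomer is intercepted by the anomeric amide on this crowded substrate, the diarylmethyl radical turns before pairing so that C3 loses its configuration, closure goes partly cis at C2, or the isodiazene tautomerises to a hydrazone. The fallback is a formal [4+1] annulation of an ortho-quinone methide with a sulfur ylide, both known reaction types. It sets out from phenol 3, aldehyde 10 and Grignard reagent 25 (made from bromide 23 as in step 14) and comes back to the route at bromide 30. Phenol 3 is acylated with Boc2O and DMAP to tert-butyl 3-bromo-2-formyl-5-(TIPS-oxy)phenyl carbonate F1. Aldehyde 10 is reduced with NaBH4 to [4-(TIPS-oxy)phenyl]methanol F2, which with tetrahydrothiophene and TfOH gives 1-[4-(TIPS-oxy)benzyl]thiolan-1-ium trifluoromethanesulfonate F3. Addition of 25 to F1 at −78 °C, transfer of the carbonate to the new alkoxide and loss of tert-butyl carbonate on warming should give the ring C ortho-quinone methide F4. The ylide from F3 (LiHMDS, −78 °C) adds to its methide carbon and the phenoxide displaces tetrahydrothiophene (5-exo-tet) to the trans-dihydrobenzofuran. Without control from nitrogen the trans product forms as two diastereomers; 30 is separated by chromatography from the (2S,3S)-ring C diastereomer F5.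

Step 13. What may go wrong: the same processes as in step 16, on the first substrate that already carries a dihydrobenzofuran next to the reacting centre. The fallback is the same known annulation; it sets out from bromide 16 (as its Grignard reagent 18, step 11), carbonate F1 and sulfonium salt F3, and comes back at bromide 23. Addition of 18 to F1 and loss of tert-butyl carbonate give the ring B ortho-quinone methide F6, the ylide from F3 closes the trans-dihydrobenzofuran, and 23 is separated by chromatography from the (2R,3R)-ring B diastereomer F7.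

Step 10. What may go wrong: the first trial of the method; N-amination of the hindered N,O-acetal nitrogen may be slow against decay of the anomeric amide, or the open imine tautomer may dominate so strongly that the reaction stalls. The fallback sets out from bromide 8 (as its Grignard reagent 11, step 8), carbonate F1 and sulfonium salt F3, and comes back at bromide 16. Addition of 11 to F1 gives the ring A ortho-quinone methide F8, and the ylide from F3 closes the racemic trans-dihydrobenzofuran. Resolution by HPLC on a chiral stationary phase gives 16 and removes its (2S,3S)-enantiomer F9.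

Further compounds

F1 | step 16 | tert-butyl 3-bromo-2-formyl-5-(TIPS-oxy)phenyl carbonate | CC(C)(C)OC(=O)Oc1cc(O[Si](C(C)C)(C(C)C)C(C)C)cc(Br)c1C=O
F2 | step 16 | [4-(TIPS-oxy)phenyl]methanol | OCc1ccc(O[Si](C(C)C)(C(C)C)C(C)C)cc1
F3 | step 16 | 1-[4-(TIPS-oxy)benzyl]thiolan-1-ium trifluoromethanesulfonate | [O-]S(=O)(=O)C(F)(F)F.C1CC[S+](C1)Cc1ccc(O[Si](C(C)C)(C(C)C)C(C)C)cc1
F4 | step 16 | ring C ortho-quinone methide, 6-[(Ar-B)methylidene]-5-bromo-3-(TIPS-oxy)cyclohexa-2,4-dien-1-one (alkene geometry not defined) | CC(C)[Si](C(C)C)(C(C)C)Oc1ccc([C@H]2Oc3cc(O[Si](C(C)C)(C(C)C)C(C)C)cc(C=C4C(=O)C=C(O[Si](C(C)C)(C(C)C)C(C)C)C=C4Br)c3[C@@H]2c2cc(O[Si](C(C)C)(C(C)C)C(C)C)cc3c2[C@@H](c2cc(O[Si](C(C)C)(C(C)C)C(C)C)cc(O[Si](C(C)C)(C(C)C)C(C)C)c2)[C@H](c2ccc(O[Si](C(C)C)(C(C)C)C(C)C)cc2)O3)cc1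
F5 | step 16 | (2S,3S)-ring C diastereomer of 30 | CC(C)[Si](C(C)C)(C(C)C)Oc1ccc([C@H]2Oc3cc(O[Si](C(C)C)(C(C)C)C(C)C)cc([C@H]4c5c(Br)cc(O[Si](C(C)C)(C(C)C)C(C)C)cc5O[C@@H]4c4ccc(O[Si](C(C)C)(C(C)C)C(C)C)cc4)c3[C@@H]2c2cc(O[Si](C(C)C)(C(C)C)C(C)C)cc3c2[C@@H](c2cc(O[Si](C(C)C)(C(C)C)C(C)C)cc(O[Si](C(C)C)(C(C)C)C(C)C)c2)[C@H](c2ccc(O[Si](C(C)C)(C(C)C)C(C)C)cc2)O3)cc1
F6 | step 13 | ring B ortho-quinone methide, 6-[(Ar-A)methylidene]-5-bromo-3-(TIPS-oxy)cyclohexa-2,4-dien-1-one (alkene geometry not defined) | O=C1C=C(O[Si](C(C)C)(C(C)C)C(C)C)C=C(Br)C1=Cc1cc(O[Si](C(C)C)(C(C)C)C(C)C)cc2c1[C@@H](c1cc(O[Si](C(C)C)(C(C)C)C(C)C)cc(O[Si](C(C)C)(C(C)C)C(C)C)c1)[C@H](c1ccc(O[Si](C(C)C)(C(C)C)C(C)C)cc1)O2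
F7 | step 13 | (2R,3R)-ring B diastereomer of 23 | CC(C)[Si](C(C)C)(C(C)C)Oc1ccc([C@@H]2Oc3cc(O[Si](C(C)C)(C(C)C)C(C)C)cc(Br)c3[C@H]2c2cc(O[Si](C(C)C)(C(C)C)C(C)C)cc3c2[C@@H](c2cc(O[Si](C(C)C)(C(C)C)C(C)C)cc(O[Si](C(C)C)(C(C)C)C(C)C)c2)[C@H](c2ccc(O[Si](C(C)C)(C(C)C)C(C)C)cc2)O3)cc1
F8 | step 10 | ring A ortho-quinone methide, 6-{[3,5-bis(TIPS-oxy)phenyl]methylidene}-5-bromo-3-(TIPS-oxy)cyclohexa-2,4-dien-1-one (alkene geometry not defined) | O=C1C=C(O[Si](C(C)C)(C(C)C)C(C)C)C=C(Br)C1=Cc1cc(O[Si](C(C)C)(C(C)C)C(C)C)cc(O[Si](C(C)C)(C(C)C)C(C)C)c1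
F9 | step 10 | (2S,3S)-enantiomer of 16 | Brc1cc(O[Si](C(C)C)(C(C)C)C(C)C)cc2c1[C@H](c1cc(O[Si](C(C)C)(C(C)C)C(C)C)cc(O[Si](C(C)C)(C(C)C)C(C)C)c1)[C@@H](c1ccc(O[Si](C(C)C)(C(C)C)C(C)C)cc1)O2
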